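If a flask is asked about at 30 % conversion, I first want the clock time of that moment, and then an order.

| setting | epsilon | delta | eta | flask |
|---|---|---|---|---|
| substrate | 0.10 M | 0.10 M | 0.10 M | 0.10 M |
| coupling partner | 0.075 M | 0.11 M | 0.15 M | 0.150 M |
| free catalyst | 16 mM | 16 mM | 24 mM | 16 mM |
| remark | run made earlier | run made earlier | run made earlier |  |

- epsilon (time / d: product / %, substrate / %): 5.00: 10, 5; 10.0: 18, 1; 15.0: 20, 3; 20.0: 29, 0
- delta (time / d: product / %, substrate / %): 2.50: 3, 16; 8.00: 21, 6; 12.0: 22, 2; 20.0: 31, 1
- eta (time / d: product / %, substrate / %): 2.50: 11, 16; 8.00: 30, 3; 12.0: 39, 1; 20.0: 44, 0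

(each reading ± 2 percentage points)

* apparent order in free catalyst when 30 % of the substrate are converted (percent change of the rate of making product for one percent more free catalyst charged)



The delta and eta runs both read 16 % substrate at 2.50 d, with 16 mM and 24 mM free catalyst, so I carry that loss over to this flask. But which law does it follow? Through that point, a first-order decay leaves 0.284 % at 8.00 d and a second-order decay leaves 5.62 %. The readings are 6 % and 3 %, so I take second order. The look time t_L, the time the substrate needs to reach the asked conversion on that law, is then:

t_L = 0.204 d

That is earlier than the first reading, by a factor of 12.3, so early readings matter most. For the order n, with P the product reading and C the free catalyst charged: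

n = ln(P_eta/P_delta) / ln(C_eta/C_delta)

This gives 0.880 at 8.00 d but 3.20 at 2.50 d. The objection is that 3 % carries a scatter of 2 percentage points. Pushing both early readings one standard deviation against me still gives 1.45.

Eta also holds more coupling partner. The epsilon and delta product readings at 20.0 d, 29 % and 31 %, lie within scatter of each other, and they are late, so I read no partner order for the early ratio from them. If I allow a partner order of one, the unpushed value falls to 2.44 and the pushed value to 0.685. I commit to an order above 1, as an estimate and not as a bound, since the pushed value lies lower.

The forecast says “Product per catalyst charged is nearly constant” and gives 0.9, lower than my unpushed estimate but higher than my pushed value.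

The flask gives 1.6, above the forecast.

    substrate + free catalyst → free catalyst + open intermediate (k = 0.751 L mol⁻¹ h⁻¹)
    free catalyst + open intermediate ⇌ catalyst intermediate (K = 8.63 L mol⁻¹, k = 2.97 L mol⁻¹ h⁻¹)
    coupling partner + catalyst intermediate → free catalyst + product (k = 0.568 L mol⁻¹ h⁻¹)
    2 substrate → homo dimer (k = 0.277 L mol⁻¹ h⁻¹)

At 1.24 d, later than t_L, this flask still makes catalyst intermediate 1.17 times as fast as it uses it up. Catalyst intermediate goes on to product at 2.0 d⁻¹, a pseudo-first-order constant with coupling partner as charged, and falls back to free catalyst and open intermediate at 8.26 d⁻¹, and the two together give a lifetime τ: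

τ = 0.0970 d

My look time spans t_L/τ = 2.10 such lifetimes.

Readings and results are calculated from invented constants; the scatter is artificial.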